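**Retrosynthetic overview** (C numbers are positions in the C20 ester chain of the target; compound numbers follow the forward route)
1. The (Z,Z)-bromodiene is made last by Z-selective mono-debromination of a 1,1-dibromodiene, which comes from a Z-enal; the E-enyne comes from a Sonogashira union of an ethynyl-oxolane ester (fragment 1) with (2Z,8E)-9-iodonona-2,8-dien-1-ol (fragment 2).
2. Fragment 1: the alkyne comes from a CH2OH group (oxidation, Ohira–Bestmann) and the ester arm from an allyl group (cross-metathesis with methyl acrylate, hydrogenation) on a trans-2-allyl-5-(benzyloxymethyl)oxolane.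
3. Ring formation (one ring only): the oxolane is closed by invertive 5-exo SN2 attack of the C5 hydroxyl on a C8 mesylate.
4. Key C–C bond C4–C5: intermolecular asymmetric allylboration of a γ-mesyloxy aldehyde, which sets C5; C8 is taken from (R)-benzyl glycidyl ether (opened with allylMgBr, then ozonolysis).
5. Fragment 2: from hept-6-yn-1-ol by hydrozirconation–iodination, oxidation, Still–Gennari olefination and iBu2AlH reduction.

Assumption: (R)-benzyl glycidyl ether, (+)-B-allyldiisopinocampheylborane (1 M in pentane), hept-6-yn-1-ol and the Still–Gennari phosphonate are bought as such.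

**Route**

Step 1
Reactants: 1 (R)-benzyl glycidyl ether [(2R)-2-[(benzyloxy)methyl]oxirane]; 2 allylmagnesium bromide
Product: 3 (2R)-1-(benzyloxy)hex-5-en-2-ol
Conditions: 2 (1.5 equiv), CuI (10 mol %), THF, −40 → 0 °C; aqueous work-up
Reagents that add atoms: none
Why: Copper-catalysed SN2 opening of the terminal epoxide by the allyl Grignard reagent occurs at the unhindered CH2, so the chiral-pool stereocentre (the future C8) is carried over untouched as 2R.

Step 2
Reactants: 3 (2R)-1-(benzyloxy)hex-5-en-2-ol
Product: 4 (2R)-1-(benzyloxy)hex-5-en-2-yl methanesulfonate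
Conditions: MsCl (1.3 equiv), Et3N (2 equiv), CH2Cl2, 0 °C
Reagents that add atoms: methanesulfonyl chloride, CS(=O)(=O)Cl
Why: O-Sulfonylation (mesylation) proceeds with retention at carbon and installs the leaving group for the later invertive ring closure.

Step 3
Reactants: 4 (2R)-1-(benzyloxy)hex-5-en-2-yl methanesulfonate
Product: 6 (2R)-1-(benzyloxy)-5-oxopentan-2-yl methanesulfonate, via secondary ozonide 5 (not isolated)
Conditions: O3, CH2Cl2, −78 °C (stop at first blue colour); then PPh3 (1.2 equiv), −78 °C → rt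
Reagents that add atoms: ozone, [O-][O+]=O
Why: Ozonolysis with reductive PPh3 work-up cleaves only the terminal alkene to the aldehyde, the mesylate and benzyl ether being inert at −78 °C when ozone is not used in excess.

Step 4
Reactants: 6 (2R)-1-(benzyloxy)-5-oxopentan-2-yl methanesulfonate; 7 (+)-B-allyldiisopinocampheylborane
Product: 9 (2R,5S)-1-(benzyloxy)-5-hydroxyoct-7-en-2-yl methanesulfonate, via borinate ester 8 (not isolated)
Conditions: 7 (1.3 equiv), Et2O, −78 °C, 2 h; then MeOH, pH 7 buffer (NaH2PO4/Na2HPO4), 30% H2O2, 0 °C → rt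
Reagents that add atoms: none
Why: Brown asymmetric allylboration through a closed chair Zimmerman–Traxler transition state delivers the allyl group to one aldehyde face under reagent control (the (+)-reagent from (−)-α-pinene gives the 5S carbinol, typically ≥ 94:6, the remote mesylate centre having no influence), and the neutral oxidative work-up frees the alcohol without triggering cyclisation.

Step 5
Reactants: 9 (2R,5S)-1-(benzyloxy)-5-hydroxyoct-7-en-2-yl methanesulfonate
Product: 10 (2S,5S)-2-[(benzyloxy)methyl]-5-(prop-2-en-1-yl)oxolane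
Conditions: NaH (1.3 equiv), THF, 0 °C → rt
Reagents that add atoms: none
Why: Intramolecular Williamson etherification (5-exo-tet SN2) of the C5 alkoxide on the mesylate carbon proceeds with clean inversion there and retention at the carbinol carbon, giving the 2,5-trans oxolane; the few percent of cis isomer from step 4 is removed by chromatography here.

Step 6
Reactants: 10 (2S,5S)-2-[(benzyloxy)methyl]-5-(prop-2-en-1-yl)oxolane; 11 methyl acrylate
Product: 12 methyl (2E)-4-[(2S,5S)-5-[(benzyloxy)methyl]oxolan-2-yl]but-2-enoate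
Conditions: 11 (5 equiv), second-generation Grubbs catalyst RuCl2(=CHPh)(H2IMes)(PCy3) (3 mol %), CH2Cl2, 40 °C
Reagents that add atoms: none
Why: Olefin cross-metathesis of a terminal alkene with the electron-poor acrylate is selective for the E cross-product because acrylate homodimerises slowly, and no stereocentre is touched.

Step 7
Reactants: 12 methyl (2E)-4-[(2S,5S)-5-[(benzyloxy)methyl]oxolan-2-yl]but-2-enoate
Product: 14 methyl 4-[(2R,5S)-5-(hydroxymethyl)oxolan-2-yl]butanoate, via saturated benzyl ether 13 (not isolated)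
Conditions: H2 (1 atm), 10% Pd/C, MeOH, rt
Reagents that add atoms: none
Why: Heterogeneous catalytic hydrogenation saturates the enoate C=C and then hydrogenolyses the benzyl ether in the same pot, leaving the ester, the oxolane and both stereocentres unchanged (the descriptor at the chain-bearing carbon changes from S to R only through CIP priorities).

Step 8
Reactants: 14 methyl 4-[(2R,5S)-5-(hydroxymethyl)oxolan-2-yl]butanoate
Product: 15 methyl 4-[(2R,5S)-5-formyloxolan-2-yl]butanoate
Conditions: Dess–Martin periodinane (1.3 equiv), NaHCO3 (3 equiv), CH2Cl2, 0 °C → rt; used crude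
Reagents that add atoms: none
Why: Dess–Martin oxidation gives the α-alkoxy aldehyde under buffered, non-enolising conditions, so the adjacent stereocentre is preserved.

Step 9
Reactants: 15 methyl 4-[(2R,5S)-5-formyloxolan-2-yl]butanoate
Product: 16 methyl 4-[(2R,5S)-5-ethynyloxolan-2-yl]butanoate
Conditions: dimethyl (1-diazo-2-oxopropyl)phosphonate (1.5 equiv), K2CO3 (2 equiv), MeOH, 0 °C → rt
Reagents that add atoms: dimethyl (1-diazo-2-oxopropyl)phosphonate, COP(=O)(OC)C(=[N+]=[N-])C(C)=O
Why: Seyferth–Gilbert homologation with the Ohira–Bestmann reagent (in situ diazomethylphosphonate, Horner–Wadsworth–Emmons-type addition, N2 loss and 1,2-hydride shift of the alkylidene carbene) gives the terminal alkyne under mild K2CO3/MeOH conditions that leave the methyl ester and, at 0 °C, the α-stereocentre intact.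

Step 10
Reactants: 17 hept-6-yn-1-ol
Product: 19 (6E)-7-iodohept-6-en-1-ol, via alkenylzirconocene 18 (not isolated)
Conditions: Cp2Zr(H)Cl (2.3 equiv), THF, rt, dark; then I2 (1.2 equiv), 0 °C; aq. Na2S2O3 work-up
Reagents that add atoms: iodine, II
Why: Hydrozirconation is a syn, anti-Markovnikov addition of Zr–H to the terminal alkyne (one equivalent is spent on the hydroxyl), and iodinolysis of the C–Zr bond with retention gives only the E-iodoalkene.

Step 11
Reactants: 19 (6E)-7-iodohept-6-en-1-ol
Product: 20 (6E)-7-iodohept-6-enal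
Conditions: Dess–Martin periodinane (1.3 equiv), NaHCO3 (3 equiv), CH2Cl2, 0 °C → rt
Reagents that add atoms: none
Why: Dess–Martin oxidation of the primary alcohol stops at the aldehyde and does not touch the alkenyl iodide.

Step 12
Reactants: 20 (6E)-7-iodohept-6-enal; 21 methyl 2-[bis(2,2,2-trifluoroethoxy)phosphoryl]acetate
Product: 22 methyl (2Z,8E)-9-iodonona-2,8-dienoate
Conditions: 21 (1.2 equiv), KN(SiMe3)2 (1.15 equiv), 18-crown-6 (3 equiv), THF, −78 °C
Reagents that add atoms: none
Why: In the Still–Gennari variant of the Horner–Wadsworth–Emmons reaction the electron-poor trifluoroethyl phosphonate with a dissociated potassium counter-ion eliminates fast from the kinetic adduct and gives the Z-enoate (typically > 15:1).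

Step 13
Reactants: 22 methyl (2Z,8E)-9-iodonona-2,8-dienoate
Product: 23 (2Z,8E)-9-iodonona-2,8-dien-1-ol
Conditions: iBu2AlH (2.5 equiv), CH2Cl2, −78 °C; aq. potassium sodium tartrate
Reagents that add atoms: none
Why: 1,2-Reduction of the enoate by iBu2AlH at −78 °C gives the allylic alcohol without touching the alkenyl iodide or either alkene geometry.

Step 14
Reactants: 16 methyl 4-[(2R,5S)-5-ethynyloxolan-2-yl]butanoate; 23 (2Z,8E)-9-iodonona-2,8-dien-1-ol
Product: 24 methyl 4-[(2R,5S)-5-[(3E,9Z)-11-hydroxyundeca-3,9-dien-1-yn-1-yl]oxolan-2-yl]butanoate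
Conditions: PdCl2(PPh3)2 (5 mol %), CuI (10 mol %), Et3N, THF (degassed), rt
Reagents that add atoms: none
Why: In the Sonogashira coupling, oxidative addition of zerovalent palladium into the alkenyl C–I bond and transmetalation from the copper acetylide proceed with retention, giving the E-enyne while the free allylic hydroxyl and the ester are tolerated.

Step 15
Reactants: 24 methyl 4-[(2R,5S)-5-[(3E,9Z)-11-hydroxyundeca-3,9-dien-1-yn-1-yl]oxolan-2-yl]butanoate
Product: 25 methyl 4-[(2R,5S)-5-[(3E,9Z)-11-oxoundeca-3,9-dien-1-yn-1-yl]oxolan-2-yl]butanoate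
Conditions: Dess–Martin periodinane (1.3 equiv), NaHCO3 (3 equiv), CH2Cl2, 0 °C; used at once
Reagents that add atoms: none
Why: Buffered Dess–Martin oxidation at 0 °C converts the Z-allylic alcohol into the Z-enal without acid- or base-mediated isomerisation.

Step 16
Reactants: 25 methyl 4-[(2R,5S)-5-[(3E,9Z)-11-oxoundeca-3,9-dien-1-yn-1-yl]oxolan-2-yl]butanoate
Product: 26 methyl 4-[(2R,5S)-5-[(3E,9Z)-12,12-dibromododeca-3,9,11-trien-1-yn-1-yl]oxolan-2-yl]butanoate
Conditions: CBr4 (2 equiv), PPh3 (4 equiv), 2,6-lutidine (2 equiv), CH2Cl2, 0 °C (ylide pre-formed, aldehyde added last)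
Reagents that add atoms: carbon tetrabromide, BrC(Br)(Br)Br
Why: In the Ramirez dibromo-olefination (first half of the Corey–Fuchs sequence) the pre-formed ylide Ph3P=CBr2 undergoes a Wittig reaction with the aldehyde only, the ester being inert, and the cold, buffered conditions keep the 9Z alkene.

Step 17
Reactants: 26 methyl 4-[(2R,5S)-5-[(3E,9Z)-12,12-dibromododeca-3,9,11-trien-1-yn-1-yl]oxolan-2-yl]butanoate
Product: 27 methyl 4-[(2R,5S)-5-[(3E,9Z,11Z)-12-bromododeca-3,9,11-trien-1-yn-1-yl]oxolan-2-yl]butanoate
Conditions: Bu3SnH (1.1 equiv), Pd(PPh3)4 (5 mol %), toluene, rt, dark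
Reagents that add atoms: none
Why: In the palladium-catalysed hydrogenolysis of 1,1-dibromoalkenes (Uenishi method) zerovalent palladium inserts selectively into the C–Br bond trans to the diene chain and hydride transfer with retention leaves the cis bromine, giving the 11Z bromodiene.

**Compound list**

1 | (R)-benzyl glycidyl ether, (2R)-2-[(benzyloxy)methyl]oxirane | C1O[C@H]1COCc2ccccc2 | starting material
2 | allylmagnesium bromide | C=CC[Mg]Br | starting material
3 | (2R)-1-(benzyloxy)hex-5-en-2-ol | C=CCC[C@@H](O)COCc1ccccc1 | intermediate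
4 | (2R)-1-(benzyloxy)hex-5-en-2-yl methanesulfonate | C=CCC[C@@H](OS(C)(=O)=O)COCc1ccccc1 | intermediate
5 | (2R)-1-(benzyloxy)-4-(1,2,4-trioxolan-3-yl)butan-2-yl methanesulfonate (secondary ozonide, both configurations at the trioxolane carbon) | C1OC(CC[C@@H](OS(C)(=O)=O)COCc2ccccc2)OO1 | intermediate (not isolated)
6 | (2R)-1-(benzyloxy)-5-oxopentan-2-yl methanesulfonate | O=CCC[C@@H](OS(C)(=O)=O)COCc1ccccc1 | intermediate
7 | (+)-B-allyldiisopinocampheylborane (isopinocampheyl groups from (−)-α-pinene) | C=CCB([C@H]1C[C@H]2C[C@@H]([C@@H]1C)C2(C)C)[C@H]1C[C@H]2C[C@@H]([C@@H]1C)C2(C)C | starting material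
8 | (2R,5S)-1-(benzyloxy)-5-[(diisopinocampheylboranyl)oxy]oct-7-en-2-yl methanesulfonate (borinate ester) | C=CC[C@@H](OB([C@H]1C[C@H]2C[C@@H]([C@@H]1C)C2(C)C)[C@H]1C[C@H]2C[C@@H]([C@@H]1C)C2(C)C)CC[C@@H](OS(C)(=O)=O)COCc1ccccc1 | intermediate (not isolated)
9 | (2R,5S)-1-(benzyloxy)-5-hydroxyoct-7-en-2-yl methanesulfonate | C=CC[C@@H](O)CC[C@@H](OS(C)(=O)=O)COCc1ccccc1 | intermediate
10 | (2S,5S)-2-[(benzyloxy)methyl]-5-(prop-2-en-1-yl)oxolane (2,5-trans) | C=CC[C@@H]1CC[C@@H](COCc2ccccc2)O1 | intermediate
11 | methyl acrylate | C=CC(=O)OC | starting material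
12 | methyl (2E)-4-[(2S,5S)-5-[(benzyloxy)methyl]oxolan-2-yl]but-2-enoate | COC(=O)/C=C/C[C@@H]1CC[C@@H](COCc2ccccc2)O1 | intermediate
13 | methyl 4-[(2R,5S)-5-[(benzyloxy)methyl]oxolan-2-yl]butanoate (saturated benzyl ether) | COC(=O)CCC[C@@H]1CC[C@@H](COCc2ccccc2)O1 | intermediate (not isolated)
14 | methyl 4-[(2R,5S)-5-(hydroxymethyl)oxolan-2-yl]butanoate | COC(=O)CCC[C@@H]1CC[C@@H](CO)O1 | intermediate
15 | methyl 4-[(2R,5S)-5-formyloxolan-2-yl]butanoate | COC(=O)CCC[C@@H]1CC[C@@H](C=O)O1 | intermediate
16 | methyl 4-[(2R,5S)-5-ethynyloxolan-2-yl]butanoate | COC(=O)CCC[C@@H]1CC[C@@H](C#C)O1 | intermediate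
17 | hept-6-yn-1-ol | C#CCCCCCO | starting material
18 | chlorobis(cyclopentadienyl)[(1E)-7-{[chlorobis(cyclopentadienyl)zirconio]oxy}hept-1-en-1-yl]zirconium (alkenylzirconocene, Cp drawn σ-bound) | Cl[Zr](OCCCCC/C=C/[Zr](Cl)(C1C=CC=C1)C1C=CC=C1)(C1C=CC=C1)C1C=CC=C1 | intermediate (not isolated)
19 | (6E)-7-iodohept-6-en-1-ol | OCCCCC/C=C/I | intermediate
20 | (6E)-7-iodohept-6-enal | O=CCCCC/C=C/I | intermediate
21 | methyl 2-[bis(2,2,2-trifluoroethoxy)phosphoryl]acetate | COC(=O)CP(=O)(OCC(F)(F)F)OCC(F)(F)F | starting material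
22 | methyl (2Z,8E)-9-iodonona-2,8-dienoate | COC(=O)/C=C\CCCC/C=C/I | intermediate
23 | (2Z,8E)-9-iodonona-2,8-dien-1-ol | OC/C=C\CCCC/C=C/I | intermediate
24 | methyl 4-[(2R,5S)-5-[(3E,9Z)-11-hydroxyundeca-3,9-dien-1-yn-1-yl]oxolan-2-yl]butanoate | COC(=O)CCC[C@@H]1CC[C@@H](C#C/C=C/CCCC/C=C\CO)O1 | intermediate
25 | methyl 4-[(2R,5S)-5-[(3E,9Z)-11-oxoundeca-3,9-dien-1-yn-1-yl]oxolan-2-yl]butanoate | COC(=O)CCC[C@@H]1CC[C@@H](C#C/C=C/CCCC/C=C\C=O)O1 | intermediate
26 | methyl 4-[(2R,5S)-5-[(3E,9Z)-12,12-dibromododeca-3,9,11-trien-1-yn-1-yl]oxolan-2-yl]butanoate | COC(=O)CCC[C@@H]1CC[C@@H](C#C/C=C/CCCC/C=C\C=C(Br)Br)O1 | intermediate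
27 | methyl 4-[(2R,5S)-5-[(3E,9Z,11Z)-12-bromododeca-3,9,11-trien-1-yn-1-yl]oxolan-2-yl]butanoate | COC(=O)CCC[C@@H]1CC[C@@H](C#C/C=C/CCCC/C=C\C=C/Br)O1 | target

**Totals**

Total step count: 17. Longest linear sequence: 13 steps (steps 1–9, then 14–17, from compound 1); fragment 2 takes 4 steps (10–13).

**Three steps most likely to fail, with fallbacks**

Step 9 (risk: base-mediated epimerisation of the α-alkoxy aldehyde next to the ring oxygen, giving some cis-oxolane). The fallback sets out from 15 and comes back at 16. Aldehyde 15 is treated with CBr4/PPh3/2,6-lutidine in CH2Cl2 at 0 °C, conditions that do not enolise it, to give methyl 4-[(2R,5S)-5-(2,2-dibromoethenyl)oxolan-2-yl]butanoate F1. HBr is then eliminated with NaN(SiMe3)2 in THF at −78 °C to give methyl 4-[(2R,5S)-5-(bromoethynyl)oxolan-2-yl]butanoate F2, in which the ring stereocentre is no longer next to a carbonyl. Bromine–magnesium exchange with iPrMgCl·LiCl at −78 °C (methyl ester tolerated) and protonation with aq. NH4Cl gives 16.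

Step 16 (risk: Z → E isomerisation or decomposition of the Z-enal under the phosphine/bromide conditions of the dibromo-olefination). The fallback sets out from 25 and comes back at 27. Enal 25 is added at −78 °C to the ylide Ph3P=CHBr, made from (bromomethyl)triphenylphosphonium bromide and KOtBu in THF. This Z-selective Wittig bromomethylenation gives 27 directly, bypasses 26, and makes no new compound (F0); the minor 11E isomer would be removed on AgNO3-impregnated silica.

Step 17 (risk: hydrostannation or over-reduction at the conjugated enyne by the tin hydride/palladium system, and tin residues in the final product). The fallback sets out from 23, with 16 kept in hand, and comes back at 27. Alcohol 23 is oxidised (Dess–Martin periodinane, NaHCO3, 0 °C) to (2Z,8E)-9-iodonona-2,8-dienal F3. Wittig reaction of it with Ph3P=CHBr at −78 °C gives (1Z,3Z,9E)-1-bromo-10-iododeca-1,3,9-triene F4, whose geometric isomers can be separated at this small-fragment stage. The union is then made last: an iodide-selective Sonogashira coupling of F4 with 16 (PdCl2(PPh3)2, CuI, Et3N, THF, 0 °C → rt), in which the alkenyl iodide reacts far faster than the dienyl bromide, gives 27 with no tin hydride near the enyne.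

**Further compounds**

F1 | step 9 | methyl 4-[(2R,5S)-5-(2,2-dibromoethenyl)oxolan-2-yl]butanoate | COC(=O)CCC[C@@H]1CC[C@@H](C=C(Br)Br)O1
F2 | step 9 | methyl 4-[(2R,5S)-5-(bromoethynyl)oxolan-2-yl]butanoate | COC(=O)CCC[C@@H]1CC[C@@H](C#CBr)O1
F0 | step 16 | none | none
F3 | step 17 | (2Z,8E)-9-iodonona-2,8-dienal | O=C/C=C\CCCC/C=C/I
F4 | step 17 | (1Z,3Z,9E)-1-bromo-10-iododeca-1,3,9-triene | Br/C=C\C=C/CCCC/C=C/I
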